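**Retrosynthetic overview**

- The target is a 3,3'-linked bis(4-aryl-chroman-2-one), (3S,4R,3'S,4'R), with the 4-aryl group and the 3,3' bond cis in each ring. The last operations are global O-demethylation, preceded by double kinetic protonation of a bis-enolate, which sets C3 and C3' from C4 and C4'.
- The central C3–C3' bond is made by a copper-catalysed radical coupling of the ring A silyl ketene acetal with the ring B α-bromolactone (new method), joining two separately built halves.
- Each half is a (4R)-4-aryl-chroman-2-one, made by rhodium/(R)-SEGPHOS 1,4-addition of 4-methoxyphenylboronic acid to a coumarin; this sets C4 and C4'.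
- Each coumarin (lactone ring A, lactone ring B, formed separately on a pre-existing benzene ring) comes from a phenol and ethyl propiolate by palladium-catalysed C–H hydroarylation/lactonisation.
- The phenols come from resorcinol (iridium C–H borylation/oxidation) and from 1,4-benzoquinone (Thiele–Winter acetoxylation, then two ortho-lithiation/oxidation cycles); the boronic acid comes from 4-iodophenol.

Locants: unprimed = ring A half (5,7-dioxygenated), primed = ring B half (5,6,7,8-tetraoxygenated). Methyl ethers are the only protecting groups.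

**Route**

Step 1
Reactants: 1 4-iodophenol
Product: 2 4-iodoanisole
Conditions: MeI, K2CO3, acetone, reflux
Reagents that add atoms: iodomethane, CI
Why: Williamson O-methylation masks the phenol for the organometallic steps that follow.

Step 2
Reactants: 2 4-iodoanisole
Product: 5 (4-methoxyphenyl)boronic acid, via 4-methoxyphenylmagnesium chloride 3 (not isolated), via dimethyl (4-methoxyphenyl)boronate 4 (not isolated)
Conditions: i-PrMgCl·LiCl, THF, 0 °C → rt; B(OMe)3, −78 °C → rt; 1 M HCl
Reagents that add atoms: trimethyl borate, COB(OC)OC; water, O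
Why: Iodine–magnesium exchange, borate trapping and hydrolysis is the standard arylboronic acid synthesis and tolerates the methyl ether.

Step 3
Reactants: 6 resorcinol
Product: 7 1,3-dimethoxybenzene
Conditions: Me2SO4, K2CO3, acetone, reflux
Reagents that add atoms: dimethyl sulfate, COS(=O)(=O)OC
Why: Double Williamson etherification gives robust ethers and leaves C5 as the only unhindered C–H for the next step.

Step 4
Reactants: 7 1,3-dimethoxybenzene
Product: 9 3,5-dimethoxyphenol, via 3,5-dimethoxyphenyl pinacol boronate 8 (not isolated)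
Conditions: [Ir(OMe)(cod)]2 (1.5 mol%), dtbpy (3 mol%), B2pin2 (0.6 equiv), THF, 80 °C; then KHSO5 (as 2KHSO5·KHSO4·K2SO4), acetone/H2O, rt
Reagents that add atoms: potassium peroxymonosulfate, [K+].[O-]S(=O)(=O)OO
Why: Iridium-catalysed C–H borylation is sterically controlled and takes only C5 (the one C–H without an ortho substituent), and the boronate is oxidised in the same pot to the phenol (C–H borylation/oxidation).

Step 5
Reactants: 9 3,5-dimethoxyphenol; 10 ethyl propiolate
Product: 12 5,7-dimethoxy-2H-chromen-2-one, via ethyl (Z)-3-(2-hydroxy-4,6-dimethoxyphenyl)acrylate 11 (not isolated)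
Conditions: Pd(OAc)2 (3 mol%), CF3CO2H/CH2Cl2, 0 °C → rt
Reagents that add atoms: none
Why: Palladium-catalysed trans-hydroarylation of the alkynoate by the electron-rich C–H ortho to the hydroxyl (Fujiwara-type C–H activation, phenol–propiolate coumarin synthesis) gives the cis-cinnamate, which lactonises in the acid medium.

Step 6
Reactants: 12 5,7-dimethoxy-2H-chromen-2-one; 5 (4-methoxyphenyl)boronic acid
Product: 13 (4R)-5,7-dimethoxy-4-(4-methoxyphenyl)chroman-2-one
Conditions: Rh(acac)(C2H4)2 (3 mol%), (R)-SEGPHOS (3.3 mol%), 5 (4 equiv), dioxane/H2O 10:1, 60 °C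
Reagents that add atoms: none
Why: Hayashi–Miyaura rhodium-catalysed asymmetric 1,4-addition of an arylboronic acid to a coumarin sets C4, and the (R)-ligand, which gives (R)-4-arylchroman-2-ones from coumarin itself, is expected to give 4R here because the CIP order at C4 is unchanged.

Step 7
Reactants: 14 1,4-benzoquinone
Product: 15 1,2,4-triacetoxybenzene
Conditions: Ac2O, H2SO4 (cat.), 40–50 °C
Reagents that add atoms: acetic anhydride, CC(=O)OC(C)=O
Why: Thiele–Winter acetoxylation (acid-catalysed conjugate addition of acetate, enolisation, acetylation) installs the third ring oxygen.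

Step 8
Reactants: 15 1,2,4-triacetoxybenzene
Product: 17 1,2,4-trimethoxybenzene, via benzene-1,2,4-triol 16 (not isolated)
Conditions: NaOH, Me2SO4, H2O/MeOH, Na2S2O4 (cat.), N2, 0 → 50 °C
Reagents that add atoms: dimethyl sulfate, COS(=O)(=O)OC
Why: Saponification and in situ Williamson methylation under reducing, oxygen-free conditions avoids isolating the air-sensitive triol.

Step 9
Reactants: 17 1,2,4-trimethoxybenzene
Product: 20 2,3,6-trimethoxyphenol, via 3-lithio-1,2,4-trimethoxybenzene 18 (not isolated), via dimethyl (2,3,6-trimethoxyphenyl)boronate 19 (not isolated)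
Conditions: n-BuLi, THF, 0 °C → rt; B(OMe)3, −78 °C → rt; AcOH, 30% H2O2, 0 °C → rt
Reagents that add atoms: hydrogen peroxide, OO
Why: Directed ortho-metalation occurs at C3, the only position flanked by two methoxy groups, and borate trapping with peroxide oxidation turns the aryllithium into the phenol.

Step 10
Reactants: 20 2,3,6-trimethoxyphenol
Product: 21 1,2,3,4-tetramethoxybenzene
Conditions: MeI, K2CO3, DMF, 40 °C
Reagents that add atoms: iodomethane, CI
Why: Williamson O-methylation of the hindered phenoxide in a dipolar aprotic solvent.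

Step 11
Reactants: 21 1,2,3,4-tetramethoxybenzene
Product: 24 2,3,4,5-tetramethoxyphenol, via 2,3,4,5-tetramethoxyphenyllithium 22 (not isolated), via dimethyl (2,3,4,5-tetramethoxyphenyl)boronate 23 (not isolated)
Conditions: n-BuLi, TMEDA, THF, 0 °C → rt; B(OMe)3, −78 °C → rt; AcOH, 30% H2O2, 0 °C
Reagents that add atoms: hydrogen peroxide, OO
Why: Directed ortho-metalation at one of the two equivalent remaining C–H positions followed by borylation/oxidation gives the phenol with a single free ortho C–H.

Step 12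
Reactants: 24 2,3,4,5-tetramethoxyphenol; 10 ethyl propiolate
Product: 26 5,6,7,8-tetramethoxy-2H-chromen-2-one, via ethyl (Z)-3-(2-hydroxy-3,4,5,6-tetramethoxyphenyl)acrylate 25 (not isolated)
Conditions: Pd(OAc)2 (5 mol%), CF3CO2H/CH2Cl2, 0 °C → rt
Reagents that add atoms: none
Why: The same palladium-catalysed phenol–propiolate C–H hydroarylation/lactonisation as in step 5, with regiochemistry forced because the only aromatic C–H is ortho to the hydroxyl.

Step 13
Reactants: 26 5,6,7,8-tetramethoxy-2H-chromen-2-one; 5 (4-methoxyphenyl)boronic acid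
Product: 27 (4R)-5,6,7,8-tetramethoxy-4-(4-methoxyphenyl)chroman-2-one
Conditions: Rh(acac)(C2H4)2 (5 mol%), (R)-SEGPHOS (5.5 mol%), 5 (5 equiv), dioxane/H2O 10:1, 60 °C
Reagents that add atoms: none
Why: Hayashi–Miyaura asymmetric 1,4-addition as in step 6 sets C4' as R by the same catalyst-controlled facial selection.

Step 14
Reactants: 27 (4R)-5,6,7,8-tetramethoxy-4-(4-methoxyphenyl)chroman-2-one
Product: 29 (3S,4R)-3-bromo-5,6,7,8-tetramethoxy-4-(4-methoxyphenyl)chroman-2-one, via ring B lithium enolate 28 (not isolated)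
Conditions: LiN(SiMe3)2, THF, −78 °C; cannulate into NBS, THF, −78 °C; AcOH quench
Reagents that add atoms: N-bromosuccinimide, O=C1CCC(=O)N1Br
Why: Electrophilic α-bromination of the lactone enolate occurs anti to the pseudoaxial C4 aryl group to give the 3,4-trans bromide (the C3 configuration is not carried into the target), and the fully substituted benzo ring cannot be brominated.

Step 15
Reactants: 13 (4R)-5,7-dimethoxy-4-(4-methoxyphenyl)chroman-2-one; 29 (3S,4R)-3-bromo-5,6,7,8-tetramethoxy-4-(4-methoxyphenyl)chroman-2-one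
Product: 32 (3R,3'R,4R,4'R)-5,5',6',7,7',8'-hexamethoxy-4,4'-bis(4-methoxyphenyl)-[3,3'-bichromane]-2,2'-dione, via ring A lithium enolate 30 (not isolated), via ring A trimethylsilyl ketene acetal 31 (not isolated)
Conditions: 13 (1.3 equiv), LiN(SiMe3)2, Me3SiCl, THF, −78 °C → rt, filter under Ar, solvent swap; then 29 (1.0 equiv), CuBr (10 mol%), tris(2-pyridylmethyl)amine (12 mol%), MeCN/PhMe 1:3, 25–40 °C, Ar
Reagents that add atoms: none
Why: Proposed new method: monovalent copper abstracts bromine from 29 as in atom-transfer radical chemistry, the electrophilic α-lactonyl radical adds to C3 of the electron-rich ketene acetal 31 anti to the C4 aryl group, and the resulting α-silyloxy radical is oxidised by the divalent copper bromide and loses Me3SiBr to regenerate the catalyst, forming the C3–C3' bond (3,4-trans in both rings expected, any C3/C3' epimers are carried on and erased in step 16); the closest known reaction type is the copper-catalysed Kharasch-type radical alkylation of silyl enol ethers with tertiary α-bromo carbonyl compounds, not yet shown for a secondary α-bromolactone with a lactone ketene acetal to give a vicinally branched bis-lactone.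

Step 16
Reactants: 32 (3R,3'R,4R,4'R)-5,5',6',7,7',8'-hexamethoxy-4,4'-bis(4-methoxyphenyl)-[3,3'-bichromane]-2,2'-dione
Product: 34 (3S,3'S,4R,4'R)-5,5',6',7,7',8'-hexamethoxy-4,4'-bis(4-methoxyphenyl)-[3,3'-bichromane]-2,2'-dione, via dilithium bis-enolate 33 (not isolated)
Conditions: LiN(i-Pr)2 (2.5 equiv), THF/DMPU, −78 → −40 °C; AcOH in THF (precooled), −78 °C
Reagents that add atoms: none
Why: Double deprotonation removes both C3 stereocentres, and kinetic protonation of each enolate occurs anti to its neighbouring C4 aryl group (held pseudoaxial by peri strain with the C5 methoxy group and allylic strain), so H ends up trans and the 3,3' bond cis to the aryl group in each ring, giving 3S,3'S from 4R,4'R (diastereoselective enolate protonation).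

Step 17
Reactants: 34 (3S,3'S,4R,4'R)-5,5',6',7,7',8'-hexamethoxy-4,4'-bis(4-methoxyphenyl)-[3,3'-bichromane]-2,2'-dione
Product: 35 (3S,3'S,4R,4'R)-5,5',6',7,7',8'-hexahydroxy-4,4'-bis(4-hydroxyphenyl)-[3,3'-bichromane]-2,2'-dione
Conditions: BBr3 (20 equiv), CH2Cl2, −78 °C → rt, Ar; MeOH then H2O/ascorbic acid, 0 °C; reversed-phase purification under Ar
Reagents that add atoms: none
Why: Lewis-acid O-demethylation with BBr3 cleaves all eight aryl methyl ethers while the δ-lactones stay closed (or re-close on acidic work-up, the six-membered ring being favoured and both ortho hydroxyls of each aryl being equivalent) and the C–H stereocentres are untouched at low temperature.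

**Compound list**

1 | 4-iodophenol | Oc1ccc(I)cc1 | starting material
2 | 4-iodoanisole | COc1ccc(I)cc1 | intermediate
3 | 4-methoxyphenylmagnesium chloride (formed in the flask) | COc1ccc([Mg]Cl)cc1 | intermediate
4 | dimethyl (4-methoxyphenyl)boronate (formed in the flask) | COB(OC)c1ccc(OC)cc1 | intermediate
5 | (4-methoxyphenyl)boronic acid | COc1ccc(B(O)O)cc1 | intermediate
6 | resorcinol | Oc1cccc(O)c1 | starting material
7 | 1,3-dimethoxybenzene | COc1cccc(OC)c1 | intermediate
8 | 2-(3,5-dimethoxyphenyl)-4,4,5,5-tetramethyl-1,3,2-dioxaborolane (formed in the flask) | COc1cc(OC)cc(c1)B1OC(C)(C)C(C)(C)O1 | intermediate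
9 | 3,5-dimethoxyphenol | COc1cc(O)cc(OC)c1 | intermediate
10 | ethyl propiolate | CCOC(=O)C#C | starting material
11 | ethyl (Z)-3-(2-hydroxy-4,6-dimethoxyphenyl)acrylate (formed in the flask) | CCOC(=O)/C=C\c1c(O)cc(OC)cc1OC | intermediate
12 | 5,7-dimethoxy-2H-chromen-2-one | COc1cc(OC)c2ccc(=O)oc2c1 | intermediate
13 | (4R)-5,7-dimethoxy-4-(4-methoxyphenyl)chroman-2-one | O=C1Oc2cc(OC)cc(OC)c2[C@@H](c2ccc(OC)cc2)C1 | intermediate
14 | 1,4-benzoquinone | O=C1C=CC(=O)C=C1 | starting material
15 | 1,2,4-triacetoxybenzene | CC(=O)Oc1ccc(OC(C)=O)c(OC(C)=O)c1 | intermediate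
16 | benzene-1,2,4-triol (formed in the flask) | Oc1ccc(O)c(O)c1 | intermediate
17 | 1,2,4-trimethoxybenzene | COc1ccc(OC)c(OC)c1 | intermediate
18 | 3-lithio-1,2,4-trimethoxybenzene (formed in the flask) | [Li]c1c(OC)ccc(OC)c1OC | intermediate
19 | dimethyl (2,3,6-trimethoxyphenyl)boronate (formed in the flask) | COB(OC)c1c(OC)ccc(OC)c1OC | intermediate
20 | 2,3,6-trimethoxyphenol | COc1ccc(OC)c(OC)c1O | intermediate
21 | 1,2,3,4-tetramethoxybenzene | COc1ccc(OC)c(OC)c1OC | intermediate
22 | 2,3,4,5-tetramethoxyphenyllithium (formed in the flask) | [Li]c1cc(OC)c(OC)c(OC)c1OC | intermediate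
23 | dimethyl (2,3,4,5-tetramethoxyphenyl)boronate (formed in the flask) | COB(OC)c1cc(OC)c(OC)c(OC)c1OC | intermediate
24 | 2,3,4,5-tetramethoxyphenol | COc1cc(O)c(OC)c(OC)c1OC | intermediate
25 | ethyl (Z)-3-(2-hydroxy-3,4,5,6-tetramethoxyphenyl)acrylate (formed in the flask) | CCOC(=O)/C=C\c1c(O)c(OC)c(OC)c(OC)c1OC | intermediate
26 | 5,6,7,8-tetramethoxy-2H-chromen-2-one | COc1c(OC)c(OC)c2oc(=O)ccc2c1OC | intermediate
27 | (4R)-5,6,7,8-tetramethoxy-4-(4-methoxyphenyl)chroman-2-one | O=C1Oc2c(OC)c(OC)c(OC)c(OC)c2[C@@H](c2ccc(OC)cc2)C1 | intermediate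
28 | lithium enolate of 27, lithium (4R)-5,6,7,8-tetramethoxy-4-(4-methoxyphenyl)-4H-chromen-2-olate (formed in the flask) | [Li]OC1=C[C@H](c2ccc(OC)cc2)c2c(OC)c(OC)c(OC)c(OC)c2O1 | intermediate
29 | (3S,4R)-3-bromo-5,6,7,8-tetramethoxy-4-(4-methoxyphenyl)chroman-2-one | O=C1Oc2c(OC)c(OC)c(OC)c(OC)c2[C@@H](c2ccc(OC)cc2)[C@@H]1Br | intermediate
30 | lithium enolate of 13, lithium (4R)-5,7-dimethoxy-4-(4-methoxyphenyl)-4H-chromen-2-olate (formed in the flask) | [Li]OC1=C[C@H](c2ccc(OC)cc2)c2c(OC)cc(OC)cc2O1 | intermediate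
31 | (4R)-5,7-dimethoxy-4-(4-methoxyphenyl)-2-(trimethylsilyloxy)-4H-chromene (formed in the flask) | C[Si](C)(C)OC1=C[C@H](c2ccc(OC)cc2)c2c(OC)cc(OC)cc2O1 | intermediate
32 | (3R,3'R,4R,4'R)-5,5',6',7,7',8'-hexamethoxy-4,4'-bis(4-methoxyphenyl)-[3,3'-bichromane]-2,2'-dione (3,4-trans in both rings) | O=C1Oc2cc(OC)cc(OC)c2[C@@H](c2ccc(OC)cc2)[C@@H]1[C@@H]1C(=O)Oc2c(OC)c(OC)c(OC)c(OC)c2[C@H]1c1ccc(OC)cc1 | intermediate
33 | dilithium bis-enolate of 32, (4R,4'R)-3,3'-bi(4H-chromene)-2,2'-diolate (formed in the flask) | [Li]OC1=C(C2=C(O[Li])Oc3c(OC)c(OC)c(OC)c(OC)c3[C@H]2c2ccc(OC)cc2)[C@H](c2ccc(OC)cc2)c2c(OC)cc(OC)cc2O1 | intermediate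
34 | (3S,3'S,4R,4'R)-5,5',6',7,7',8'-hexamethoxy-4,4'-bis(4-methoxyphenyl)-[3,3'-bichromane]-2,2'-dione (3,4-cis in both rings) | O=C1Oc2cc(OC)cc(OC)c2[C@@H](c2ccc(OC)cc2)[C@H]1[C@H]1C(=O)Oc2c(OC)c(OC)c(OC)c(OC)c2[C@H]1c1ccc(OC)cc1 | intermediate
35 | (3S,3'S,4R,4'R)-5,5',6',7,7',8'-hexahydroxy-4,4'-bis(4-hydroxyphenyl)-[3,3'-bichromane]-2,2'-dione (CNP0064734.1) | O=C1Oc2cc(O)cc(O)c2[C@@H](c2ccc(O)cc2)[C@H]1[C@H]1C(=O)Oc2c(O)c(O)c(O)c(O)c2[C@H]1c1ccc(O)cc1 | target

**Step count**

Total steps: 17. Longest linear sequence: 11 (steps 7–17, from 1,4-benzoquinone); the other branches are 7 steps each (steps 1, 2, 13–17 and steps 3–6, 15–17).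

**Three steps most likely to fail, with fallbacks**

Step 15 (the proposed copper-catalysed coupling). Likely failure modes are loss of HBr from 29 to the coumarin, simple reduction of 29, and hydrolysis of 31 before the radical adds. The fallback uses known oxidative enolate coupling with a stoichiometric oxidant instead of the catalytic radical path. It sets out from 13 and 27 (3:1): both are converted to their lithium enolates with LiN(i-Pr)2 in THF at −78 °C and oxidised with copper bis(2-ethylhexanoate), warming to rt. This gives 32 as a C3/C3' epimer mixture in a statistical distribution, together with the ring A homodimer (3R,3'R,4R,4'R)-5,5',7,7'-tetramethoxy-4,4'-bis(4-methoxyphenyl)-[3,3'-bichromane]-2,2'-dione F1 and a little of the ring B homodimer (3R,3'R,4R,4'R)-5,5',6,6',7,7',8,8'-octamethoxy-4,4'-bis(4-methoxyphenyl)-[3,3'-bichromane]-2,2'-dione F2. The three products differ by two methoxy groups each and are separated by chromatography. The fallback comes back to the route at 32, and step 16 converges all C3/C3' epimers.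

Step 16 (double kinetic protonation). The dianion may form incompletely, or protonation may be less face-selective than expected. The fallback changes from substrate-controlled protonation of a lithium enolate to reagent-controlled protonation of an isolated silyl ketene acetal. It sets out from 32: soft enolisation (Me3SiOTf, Et3N, CH2Cl2, 0 °C → rt) gives the bis(trimethylsilyl ketene acetal) (4R,4'R)-5,5',6',7,7',8'-hexamethoxy-4,4'-bis(4-methoxyphenyl)-2,2'-bis(trimethylsilyloxy)-3,3'-bi(4H-chromene) F3. This is protonated with a Lewis-acid-assisted chiral Brønsted acid (BINOL monomethyl ether·SnCl4, catalytic, with stoichiometric 2,6-dimethylphenol, toluene, −78 °C; the ligand enantiomer matched to the substrate bias is chosen on the first run). The fallback comes back at 34.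

Step 13 (and, by analogy, step 6). Rhodium 1,4-addition to an electron-rich coumarin with a peri methoxy group may be slow enough that protodeboronation wins. The fallback installs the aryl group before the stereocentre and sets C4' by hydride delivery. It sets out from 2, 10 and 24: Sonogashira coupling of 2 with 10 (Pd(PPh3)2Cl2, CuI, K2CO3, THF, 65 °C) gives ethyl 3-(4-methoxyphenyl)propiolate F4. Hydroarylation of F4 with 24 (Pd(OAc)2, CF3CO2H/CH2Cl2) passes through ethyl (Z)-3-(2-hydroxy-3,4,5,6-tetramethoxyphenyl)-3-(4-methoxyphenyl)acrylate F5 and gives 5,6,7,8-tetramethoxy-4-(4-methoxyphenyl)-2H-chromen-2-one F6. Copper hydride asymmetric conjugate reduction (Cu(OAc)2·H2O, DTBM-SEGPHOS antipode chosen to give 4R, (EtO)2MeSiH, t-BuOH, PhMe) proceeds by tandem 1,4-/1,2-reduction to (4R)-5,6,7,8-tetramethoxy-4-(4-methoxyphenyl)chroman-2-ol F7. Oxidation of the lactol (PhI(OAc)2, TEMPO cat., CH2Cl2) comes back to the route at 27.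

**Further compounds**

F1 | step 15 | (3R,3'R,4R,4'R)-5,5',7,7'-tetramethoxy-4,4'-bis(4-methoxyphenyl)-[3,3'-bichromane]-2,2'-dione (major epimer drawn) | O=C1Oc2cc(OC)cc(OC)c2[C@@H](c2ccc(OC)cc2)[C@@H]1[C@@H]1C(=O)Oc2cc(OC)cc(OC)c2[C@H]1c1ccc(OC)cc1
F2 | step 15 | (3R,3'R,4R,4'R)-5,5',6,6',7,7',8,8'-octamethoxy-4,4'-bis(4-methoxyphenyl)-[3,3'-bichromane]-2,2'-dione (major epimer drawn) | O=C1Oc2c(OC)c(OC)c(OC)c(OC)c2[C@@H](c2ccc(OC)cc2)[C@@H]1[C@@H]1C(=O)Oc2c(OC)c(OC)c(OC)c(OC)c2[C@H]1c1ccc(OC)cc1
F3 | step 16 | (4R,4'R)-5,5',6',7,7',8'-hexamethoxy-4,4'-bis(4-methoxyphenyl)-2,2'-bis(trimethylsilyloxy)-3,3'-bi(4H-chromene) | C[Si](C)(C)OC1=C(C2=C(O[Si](C)(C)C)Oc3c(OC)c(OC)c(OC)c(OC)c3[C@H]2c2ccc(OC)cc2)[C@H](c2ccc(OC)cc2)c2c(OC)cc(OC)cc2O1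
F4 | step 13 | ethyl 3-(4-methoxyphenyl)propiolate | CCOC(=O)C#Cc1ccc(OC)cc1
F5 | step 13 | ethyl (Z)-3-(2-hydroxy-3,4,5,6-tetramethoxyphenyl)-3-(4-methoxyphenyl)acrylate | CCOC(=O)/C=C(/c1ccc(OC)cc1)c1c(O)c(OC)c(OC)c(OC)c1OC
F6 | step 13 | 5,6,7,8-tetramethoxy-4-(4-methoxyphenyl)-2H-chromen-2-one | COc1ccc(cc1)-c1cc(=O)oc2c(OC)c(OC)c(OC)c(OC)c12
F7 | step 13 | (4R)-5,6,7,8-tetramethoxy-4-(4-methoxyphenyl)chroman-2-ol (anomer mixture) | OC1C[C@H](c2ccc(OC)cc2)c2c(OC)c(OC)c(OC)c(OC)c2O1
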